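The data stem from a simulated flask on assumed constants; noise was put on by code.

Count the first nucleophile.

common to all: substrate 0.50 M; gas 190 mM (held)
- autumn: first nucleophile 0.12 M; temperature 5 °C; run made earlier
- winter: first nucleophile 0.19 M; temperature 25 °C; run made earlier
- larch: first nucleophile 0.250 M; temperature 40 °C; time 1.0 h
- oak: first nucleophile 0.250 M; temperature 25 °C; time 1.0 h
- cedar: first nucleophile 0.250 M; temperature 10 °C; time 1.0 h

| run | time / h | target / % | other capture product / % |
|---|---|---|---|
| autumn | 1.00 | 3 | 1 |
| autumn | 2.50 | 11 | 0 |
| autumn | 5.00 | 18 | 6 |
| autumn | 8.00 | 22 | 6 |
| winter | 0.200 | 8 | 0 |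
| winter | 0.417 | 20 | 0 |
| winter | 1.00 | 30 | 5 |
| winter | 3.00 | 33 | 23 |

(standard deviation of a reading: 1.5 percentage points)

- the earlier runs were read with a standard deviation of 1.5 percentage points
- at the start none of the gas is in solution

1. which flask leads in share of target in all that became target or other capture product ("all alike" within 1.5 percentage points) (larch / oak / cedar / all alike)
2. share of target in all that became target or other capture product, larch
3. share of target in all that became target or other capture product, oak
4. share of target in all that became target or other capture product, cedar

Oak looks nearly like the winter run: same substrate, same gas, same temperature, 25 °C. They differ in the first nucleophile, charged at 50.0% of the substrate in oak and at 38.0% in the winter run.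

Look at how the winter run ends. From 1.00 h to 3.00 h its target gains 3 percentage points, while its other capture product gains 18 points. Write the balance with one first nucleophile per target, and treat the first nucleophile, the smaller charge, as the limiting reagent. A target of 33% on a charge of 38.0% gives 86.8%: the capture yield, the part of the first nucleophile charged that stands as target at the last reading. It is a reading, with the target's scatter of 1.5 points in it.

Carry it over. If the capture yield holds at oak's larger charge, the ceiling on target in oak is 43.4% of the substrate; larch and cedar, charged alike, get the same ceiling if it holds at their temperatures too. A flask standing at that ceiling has the share ceiling over ceiling plus other capture product. For oak, start from the share read in the winter run at 1.00 h, 85.7%. Name no figure for larch until its other capture product is known.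

The forecast puts cedar first, with 62% in larch, 88% in oak and 93% in cedar, on this ground: “Other product keeps growing regardless, especially after the nucleophile is gone.” Its oak figure stands above my 85.7%.

The flasks give 73.0% in larch, 90.0% in oak and 96.5% in cedar, so cedar leads; larch stands 11 points above the forecast.

    substrate ⇌ intermediate (K = 0.160, k = 3.30 × 10⁻⁴ s⁻¹, Ea = 87.0 kJ mol⁻¹, ΔH = 6.00 kJ mol⁻¹)
    first nucleophile + intermediate → target (k = 0.0180 M⁻¹ s⁻¹, Ea = 50.0 kJ mol⁻¹)
    second nucleophile + intermediate → other capture product (k = 0.00220 M⁻¹ s⁻¹, Ea = 74.0 kJ mol⁻¹)
    2 first nucleophile → homo dimer (k = 4.10 × 10⁻⁴ M⁻¹ s⁻¹, Ea = 58.0 kJ mol⁻¹)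
    gas ⇌ second nucleophile, rate k5*(csat - [second nucleophile]) (kL = 3.90 × 10⁻⁴ s⁻¹)
    (constants at 25 °C)

Cedar at 0.339 h uses its intermediate to make target 42 times as fast as it loses it to other capture product, and at 1.0 h its target of 10.6% lies 33 points under the ceiling, with 64% of its first nucleophile left. Larch at 1.0 h, with 0.15% of its first nucleophile left, holds 42.1% target against the ceiling of 43.4%, and with its 15.5% other capture product the ceiling gives a share of 73.7%; cedar repeated at 35 °C, with 0.91% of its first nucleophile left, holds 41.3% target and 10.8% other capture product, and there the ceiling gives 80.1% against a simulated 79.2%.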